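**Kazusamycin A: total synthesis built on a carbonyl addition / semipinacol fragment union**

## Retrosynthetic overview
1. The C1 acid and the C24 lactone carbonyl are unveiled last (MnO2, then Pinnick) from an allylic alcohol and an ethyl lactol ether. No C–C bond is formed after the key step.
2. The key disconnection is C9–C10, replacing the usual C11–C13 sp2–sp2 coupling plus aldol/oxidation plan. The whole C10–C24 dienyl chain migrates from C8 to C9 of an α-silyloxy terminal epoxide (semipinacol 1,2-shift). One step creates C8=O, the C9′ hydroxyl and the C9 stereocentre, the last by inversion of the (R)-glycidate carbon.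
3. The rearrangement substrate comes from dienyllithium C10–C24 (from 27) and epoxy ketone C1–C9′ (12).
4. Compound 12 comes from a boron syn-aldol of oxiranyl ethyl ketone 10 with aldehyde 7. Compound 27 comes from two Negishi couplings and a Z-iodo-olefination. Aldehydes 7 and 20 arise from enantiomeric bromo alcohols by the same Negishi/Swern pair.
5. Ring order: the oxirane comes from the chiral pool and is consumed in the key step. The dihydropyran is made by syn-crotylation, mixed acrolein acetal formation and RCM. It is oxidised to the δ-lactone in the penultimate step.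

Assumption: kazusamycin numbering is used (C1 = acid carbon, C24 = lactone C=O, C9′ = hydroxymethyl carbon). C24 (acetal/lactol) and C8 in 28 form as epimer mixtures that are destroyed later, so they are left undefined in the SMILES.

## East fragment (C1–C9′)

**Step 1**
Reactants: 1, (R)-3-bromo-2-methylpropan-1-ol
Product: 2, (R)-(3-bromo-2-methylpropoxy)triethylsilane
Conditions: TESCl, imidazole, CH2Cl2, 0 °C → rt
Reagents that add atoms: chlorotriethylsilane, CC[Si](Cl)(CC)CC
Why: Routine silylation; the TES ether tolerates Grignard formation and can later be oxidised directly, and C5 comes untouched from the chiral pool.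

**Step 2**
Reactants: 3, but-2-yn-1-ol
Product: 4, (but-2-yn-1-yloxy)(tert-butyl)dimethylsilane
Conditions: TBSCl, imidazole, CH2Cl2, rt
Reagents that add atoms: tert-butyldimethylsilyl chloride, CC(C)(C)[Si](C)(C)Cl
Why: Routine silylation; the TBS group is chosen because it survives the TES-selective Swern oxidation in step 5.

**Step 3**
Reactants: 4
Product: 5, (E)-tert-butyl[(3-iodobut-2-en-1-yl)oxy]dimethylsilane
Conditions: Cp2Zr(H)Cl (2 equiv), THF, 40 °C; then I2, 0 °C
Reagents that add atoms: iodine, II
Why: Hydrozirconation–iodination; syn H–Zr addition equilibrates with excess reagent to place Zr on the methyl-bearing carbon, and iodinolysis with retention fixes the future 2E geometry.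

**Step 4**
Reactants: 2; 5
Product: 6, (2E,5S)-1-(tert-butyldimethylsilyloxy)-3,5-dimethyl-6-(triethylsilyloxy)hex-2-ene
Conditions: 2, Mg, THF, reflux; ZnBr2, 0 °C; then 5, PdCl2(dppf) (5 mol %), THF, rt
Reagents that add atoms: none
Why: sp3–sp2 Negishi coupling forms C3–C4 with retention of alkene geometry; dppf suppresses β-hydride elimination and C5 is not involved.

**Step 5**
Reactants: 6
Product: 7, (2S,4E)-6-(tert-butyldimethylsilyloxy)-2,4-dimethylhex-4-enal
Conditions: (COCl)2 (4 equiv), DMSO (8 equiv), CH2Cl2, −78 → −30 °C; Et3N, −78 °C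
Reagents that add atoms: none
Why: Swern oxidation applied directly to a primary TES ether (known deprotection–oxidation); the TBS ether is inert and the cold amine quench avoids C5 epimerisation.

**Step 6**
Reactants: 8, methyl (2R)-oxirane-2-carboxylate
Product: 9, (2R)-N-methoxy-N-methyloxirane-2-carboxamide
Conditions: MeNH(OMe)·HCl, i-PrMgCl, THF, −20 °C
Reagents that add atoms: N,O-dimethylhydroxylamine hydrochloride, CNOC.Cl
Why: Weinreb amidation by the magnesium amide; acyl substitution at −20 °C is faster than oxirane opening, and the future C9 is not deprotonated.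

**Step 7**
Reactants: 9
Product: 10, 1-[(2R)-oxiran-2-yl]propan-1-one
Conditions: EtMgBr (1.1 equiv), THF, −78 → −40 °C; cold NH4Cl; used as a concentrated solution because it is volatile
Reagents that add atoms: ethylmagnesium bromide, CC[Mg]Br
Why: Weinreb ketone synthesis; the stable chelated tetrahedral intermediate prevents over-addition, and the ethyl group supplies C7 and its methyl.

**Step 8**
Reactants: 10; 7
Product: 11, (2S,3R,4S,6E)-8-(tert-butyldimethylsilyloxy)-3-hydroxy-2,4,6-trimethyl-1-[(2R)-oxiran-2-yl]oct-6-en-1-one (kazusamycin 5S,6R,7S,9R)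
Conditions: 10, (–)-Ipc2BOTf [from (+)-α-pinene], i-Pr2NEt, CH2Cl2, −78 °C; 7, −78 → −20 °C; H2O2, MeOH, pH 7 buffer, 0 °C
Reagents that add atoms: none
Why: Paterson boron aldol; enolisation occurs only on the ethyl side to give the Z-enol borinate, whose Zimmerman–Traxler chair sets 6,7-syn, while the dIpc ligands (si-face attack on the aldehyde) and the dipole-minimised conformer of the α-oxirane centre both favour 6R,7S over the weak anti-Felkin bias of 7.

**Step 9**
Reactants: 11
Product: 12, the 3-O-triethylsilyl ether of 11 (C6–OTES epoxy ketone)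
Conditions: TESOTf, 2,6-lutidine, CH2Cl2, −78 °C
Reagents that add atoms: triethylsilyl triflate, CC[Si](CC)(CC)OS(=O)(=O)C(F)(F)F
Why: Low-temperature silylation blocks retro-aldol and alkoxide chemistry in the union step; the carbonyl-deactivated oxirane is not opened at −78 °C.

## West fragment (C10–C24)

**Step 10**
Reactants: 13, (S)-3-bromo-2-methylpropan-1-ol
Product: 14, (S)-(3-bromo-2-methylpropoxy)triethylsilane
Conditions: TESCl, imidazole, CH2Cl2, 0 °C → rt
Reagents that add atoms: chlorotriethylsilane, CC[Si](Cl)(CC)CC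
Why: Same silylation as step 1; C15 comes from the chiral pool.

**Step 11**
Reactants: 15, prop-2-yn-1-ol
Product: 16, (E)-3-bromo-2-methylprop-2-en-1-ol
Conditions: AlMe3 (3 equiv), Cp2ZrCl2 (25 mol %), CH2Cl2, 0 °C → rt; then NBS, THF, −30 °C
Reagents that add atoms: trimethylaluminium, C[Al](C)C; N-bromosuccinimide, O=C1CCC(=O)N1Br
Why: Negishi Zr-catalysed syn-carboalumination followed by bromodealumination with retention fixes the 10E trisubstituted geometry.

**Step 12**
Reactants: 16
Product: 17, (E)-3-bromo-2-methylprop-2-enal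
Conditions: MnO2, CH2Cl2, rt
Reagents that add atoms: none
Why: Allylic alcohol oxidation under neutral conditions leaves the alkene geometry intact.

**Step 13**
Reactants: 17
Product: 18, (1E,3E)-1-bromo-4-iodo-2-methylbuta-1,3-diene
Conditions: CrCl2, CHI3, THF/dioxane, 0 °C
Reagents that add atoms: iodoform, IC(I)I
Why: Takai olefination gives the E-vinyl iodide (12E); the vinyl bromide is inert to Cr(II) in the absence of Ni.

**Step 14**
Reactants: 14; 18
Product: 19, (1E,3E,6R)-1-bromo-2,6-dimethyl-7-(triethylsilyloxy)hepta-1,3-diene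
Conditions: 14, Mg, THF; ZnBr2, 0 °C; then 18 (1.1 equiv), Pd(PPh3)4 (5 mol %), THF, 0 °C
Reagents that add atoms: none
Why: Chemoselective sp3–sp2 Negishi coupling forms C13–C14; oxidative addition into C–I is much faster than into C–Br at 0 °C, and both alkene geometries are retained.

**Step 15**
Reactants: 19
Product: 20, (2R,4E,6E)-7-bromo-2,6-dimethylhepta-4,6-dienal
Conditions: (COCl)2, DMSO, CH2Cl2, −78 → −30 °C; Et3N, −78 °C
Reagents that add atoms: none
Why: Direct Swern oxidation of the primary TES ether as in step 5; the dienyl bromide is inert and C15 is preserved.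

**Step 16**
Reactants: 20
Product: 21, (1E,3E,6R,7Z)-1-bromo-8-iodo-2,6-dimethyldeca-1,3,7-triene
Conditions: n-PrPPh3Br, n-BuLi, THF; cannulate into I2, THF, −78 °C; NaHMDS, −20 °C; then 20, −40 °C
Reagents that add atoms: propyltriphenylphosphonium bromide, CCC[P+](c1ccccc1)(c1ccccc1)c1ccccc1.[Br-]; iodine, II
Why: Stork–Zhao-type Wittig reaction with the α-iodo ylide places iodine cis to C15 (Z-vinyl iodide), which presets the 16Z trisubstituted alkene and installs the ethyl branch.

**Step 17**
Reactants: 22, 3-(trimethylsilyl)prop-2-ynal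
Product: 23, (3R,4S)-4-methyl-1-(trimethylsilyl)hex-5-en-1-yn-3-ol
Conditions: cis-2-butene, n-BuLi, KOt-Bu, THF, −45 °C; (+)-Ipc2BOMe [from (–)-α-pinene], BF3·OEt2, −78 °C; 22; NaBO3·4H2O work-up
Reagents that add atoms: cis-2-butene, C/C=C\C
Why: Brown asymmetric (Z)-crotylboration; the chair transition state gives the syn C20-O/C21-Me pair, the lIpc ligands set the absolute sense (20S,21S in the target), and the mild perborate work-up keeps the C–Si bond.

**Step 18**
Reactants: 23
Product: 24, (3R,4S)-3-[(1-ethoxyprop-2-en-1-yl)oxy]-4-methyl-1-(trimethylsilyl)hex-5-en-1-yne (acetal epimers)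
Conditions: acrolein diethyl acetal (8 equiv), PPTS (cat.), toluene, 40 °C, reduced pressure to remove EtOH
Reagents that add atoms: acrolein diethyl acetal, C=CC(OCC)OCC
Why: Transacetalisation driven by ethanol removal installs C23–C24 already at the masked-lactone oxidation level.

**Step 19**
Reactants: 24
Product: 25, (2R,3S)-6-ethoxy-3-methyl-2-[(trimethylsilyl)ethynyl]-3,6-dihydro-2H-pyran
Conditions: Grubbs I (5 mol %), CH2Cl2 (5 mM), 40 °C
Reagents that add atoms: none
Why: Ring-closing metathesis of two monosubstituted alkenes closes the six-membered ring with the ring-enforced 22Z alkene; the silyl-capped alkyne does not undergo enyne metathesis with the first-generation catalyst.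

**Step 20**
Reactants: 25
Product: 26, (2R,3S)-6-ethoxy-2-ethynyl-3-methyl-3,6-dihydro-2H-pyran
Conditions: K2CO3, MeOH, rt
Reagents that add atoms: none
Why: Base-mediated C-desilylation; the acetal is stable to base.

**Step 21**
Reactants: 26; 21
Product: 27, (2S,3S)-2-[(1E,3Z,5R,7E,9E)-10-bromo-3-ethyl-5,9-dimethyldeca-1,3,7,9-tetraen-1-yl]-6-ethoxy-3-methyl-3,6-dihydro-2H-pyran
Conditions: 26 (1.1 equiv), Cp2Zr(H)Cl, THF, rt, dark; ZnCl2; then 21, Pd(PPh3)4 (5 mol %), 0 °C → rt
Reagents that add atoms: none
Why: Hydrozirconation (syn, giving 18E) with Zr→Zn transmetalation and Negishi alkenyl–alkenyl coupling forms C17–C18 with retention at both partners; selectivity for C–I over C–Br preserves the C10 bromide.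

## Union and endgame

**Step 22**
Reactants: 27; 12
Product: 28, tertiary silyl ether in which C8 bears OTMS, the (9R)-oxiranyl group, the C7 chain and the (10E,12E)-dienyl chain (C1-OTBS, C6-OTES, C24 ethyl acetal; C8 epimers)
Conditions: 27 (1.2 equiv), t-BuLi (2.05 equiv per 27), Et2O, −78 °C; 12, THF, −78 °C; TMSCl/Et3N, −78 → −20 °C
Reagents that add atoms: chlorotrimethylsilane, C[Si](C)(C)Cl
Why: Br/Li exchange with retention followed by 1,2-addition of the dienyllithium to the activated α-epoxy ketone, which is faster than enolisation or oxirane opening; TMSCl traps the alkoxide before Payne migration, and the C8 configuration is irrelevant because C8 becomes sp2 next.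

**Step 23 (key step)**
Reactants: 28
Product: 29, (9S)-β-hydroxy ketone with C8=O and C9 bearing CH2OH and the C10–C24 chain (C1-OTBS, C6-OTES, C24 ethyl acetal)
Conditions: BF3·OEt2 (1.1 equiv), CH2Cl2, −78 °C, 15 min; Et3N, then pH 7 buffer; brief citric acid/MeOH to cleave any C9′-OTMS
Reagents that add atoms: none
Why: Suzuki–Tsuchihashi semipinacol rearrangement of a 2,3-epoxy alcohol silyl ether; BF3 activates the unhindered oxirane and the electron-rich dienyl group migrates from C8 to C9 anti-periplanar to the breaking C9–O bond with silyloxy push, so (9R)-oxirane gives 9S by inversion with the alkene geometry retained, and acetal anomerisation is harmless.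

**Step 24**
Reactants: 29
Product: 30, lactol tetraol (free C1-OH, C6-OH, C9′-OH and C24-OH)
Conditions: AcOH/THF/H2O (3:1:1), 30 °C
Reagents that add atoms: water, O
Why: One mild aqueous acid treatment cleaves the TES ether, the primary allylic TBS ether and the allylic ethyl acetal without enolising the β,γ-unsaturated ketone.

**Step 25**
Reactants: 30
Product: 31, lactone enal (C24 lactone, C1 aldehyde)
Conditions: activated MnO2 (excess), CH2Cl2, rt
Reagents that add atoms: none
Why: MnO2 oxidises only allylic C–OH groups, taking the allylic lactol to the α,β-unsaturated δ-lactone and C1-OH to the enal; the C6 and homoallylic C9′ hydroxyls are untouched.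

**Step 26**
Reactants: 31
Product: 32, kazusamycin A
Conditions: NaClO2, NaH2PO4, 2-methyl-2-butene, t-BuOH/H2O, 0 °C
Reagents that add atoms: sodium chlorite, [Na+].[O-]Cl=O
Why: Pinnick oxidation converts the enal to the acid at about pH 4 with an HOCl scavenger, sparing the polyene, lactone, free alcohols and the epimerisable C7 and C9 centres.

## Compound list
| No. | Name | SMILES | Role |
|---|---|---|---|
| 1 | (R)-3-bromo-2-methylpropan-1-ol | `OC[C@@H](C)CBr` | starting material |
| 2 | (R)-(3-bromo-2-methylpropoxy)triethylsilane | `CC[Si](CC)(CC)OC[C@@H](C)CBr` | intermediate |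
| 3 | but-2-yn-1-ol | `CC#CCO` | starting material |
| 4 | but-2-yn-1-ol TBS ether | `CC#CCO[Si](C)(C)C(C)(C)C` | intermediate |
| 5 | (E)-3-iodobut-2-enyl TBS ether | `I/C(C)=C/CO[Si](C)(C)C(C)(C)C` | intermediate |
| 6 | C1–C6 bis-silyl ether (2E,5S) | `CC[Si](CC)(CC)OC[C@@H](C)C/C(C)=C/CO[Si](C)(C)C(C)(C)C` | intermediate |
| 7 | (2S,4E)-6-(TBSO)-2,4-dimethylhex-4-enal | `O=C[C@@H](C)C/C(C)=C/CO[Si](C)(C)C(C)(C)C` | intermediate |
| 8 | methyl (2R)-oxirane-2-carboxylate | `COC(=O)[C@H]1CO1` | starting material |
| 9 | (2R)-N-methoxy-N-methyloxirane-2-carboxamide | `CON(C)C(=O)[C@H]1CO1` | intermediate |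
| 10 | 1-[(2R)-oxiran-2-yl]propan-1-one | `CCC(=O)[C@H]1CO1` | intermediate |
| 11 | syn-aldol epoxy ketone (5S,6R,7S,9R) | `O=C([C@H]1CO1)[C@@H](C)[C@H](O)[C@@H](C)C/C(C)=C/CO[Si](C)(C)C(C)(C)C` | intermediate |
| 12 | C6-OTES epoxy ketone (East fragment) | `O=C([C@H]1CO1)[C@@H](C)[C@H](O[Si](CC)(CC)CC)[C@@H](C)C/C(C)=C/CO[Si](C)(C)C(C)(C)C` | intermediate |
| 13 | (S)-3-bromo-2-methylpropan-1-ol | `OC[C@H](C)CBr` | starting material |
| 14 | (S)-(3-bromo-2-methylpropoxy)triethylsilane | `CC[Si](CC)(CC)OC[C@H](C)CBr` | intermediate |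
| 15 | prop-2-yn-1-ol | `C#CCO` | starting material |
| 16 | (E)-3-bromo-2-methylprop-2-en-1-ol | `OC/C(C)=C/Br` | intermediate |
| 17 | (E)-3-bromo-2-methylprop-2-enal | `O=C/C(C)=C/Br` | intermediate |
| 18 | (1E,3E)-1-bromo-4-iodo-2-methylbuta-1,3-diene | `I/C=C/C(C)=C/Br` | intermediate |
| 19 | (1E,3E,6R)-1-bromo-2,6-dimethyl-7-(TESO)hepta-1,3-diene | `CC[Si](CC)(CC)OC[C@H](C)C/C=C/C(C)=C/Br` | intermediate |
| 20 | (2R,4E,6E)-7-bromo-2,6-dimethylhepta-4,6-dienal | `O=C[C@H](C)C/C=C/C(C)=C/Br` | intermediate |
| 21 | (1E,3E,6R,7Z)-1-bromo-8-iodo-2,6-dimethyldeca-1,3,7-triene | `CCC(=C/[C@H](C)C/C=C/C(C)=C/Br)/I` | intermediate |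
| 22 | 3-(trimethylsilyl)prop-2-ynal | `C[Si](C)(C)C#CC=O` | starting material |
| 23 | (3R,4S)-4-methyl-1-(trimethylsilyl)hex-5-en-1-yn-3-ol | `C[Si](C)(C)C#C[C@H](O)[C@@H](C)C=C` | intermediate |
| 24 | mixed acrolein ethyl acetal of 23 | `C[Si](C)(C)C#C[C@H](OC(OCC)C=C)[C@@H](C)C=C` | intermediate |
| 25 | (2R,3S)-6-ethoxy-3-methyl-2-(TMS-ethynyl)-3,6-dihydro-2H-pyran | `C[Si](C)(C)C#C[C@@H]1OC(OCC)C=C[C@@H]1C` | intermediate |
| 26 | (2R,3S)-6-ethoxy-2-ethynyl-3-methyl-3,6-dihydro-2H-pyran | `C#C[C@@H]1OC(OCC)C=C[C@@H]1C` | intermediate |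
| 27 | West tetraenyl bromide (C10–C24) | `CCC(=C/[C@H](C)C/C=C/C(C)=C/Br)/C=C/[C@@H]1OC(OCC)C=C[C@@H]1C` | intermediate |
| 28 | C8 tertiary TMS ether / (9R)-oxirane adduct | `CCC(=C/[C@H](C)C/C=C/C(C)=C/C(O[Si](C)(C)C)([C@H]1CO1)[C@@H](C)[C@H](O[Si](CC)(CC)CC)[C@@H](C)C/C(C)=C/CO[Si](C)(C)C(C)(C)C)/C=C/[C@@H]1OC(OCC)C=C[C@@H]1C` | intermediate |
| 29 | (9S)-β-hydroxy ketone, protected | `CCC(=C/[C@H](C)C/C=C/C(C)=C/[C@@H](CO)C(=O)[C@@H](C)[C@H](O[Si](CC)(CC)CC)[C@@H](C)C/C(C)=C/CO[Si](C)(C)C(C)(C)C)/C=C/[C@@H]1OC(OCC)C=C[C@@H]1C` | intermediate |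
| 30 | lactol tetraol | `CCC(=C/[C@H](C)C/C=C/C(C)=C/[C@@H](CO)C(=O)[C@@H](C)[C@H](O)[C@@H](C)C/C(C)=C/CO)/C=C/[C@@H]1OC(O)C=C[C@@H]1C` | intermediate |
| 31 | lactone enal | `CCC(=C/[C@H](C)C/C=C/C(C)=C/[C@@H](CO)C(=O)[C@@H](C)[C@H](O)[C@@H](C)C/C(C)=C/C=O)/C=C/[C@@H]1OC(=O)C=C[C@@H]1C` | intermediate |
| 32 | kazusamycin A | `CCC(=C/[C@H](C)C/C=C/C(C)=C/[C@@H](CO)C(=O)[C@@H](C)[C@H](O)[C@@H](C)C/C(C)=C/C(=O)O)/C=C/[C@@H]1OC(=O)C=C[C@@H]1C` | target |

## Step count
- Total steps: 26.
- Longest linear sequence: 12 steps (15 → 16 → 17 → 18 → 19 → 20 → 21 → 27 → 28 → 29 → 30 → 31 → 32).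

## Three steps most likely to fail
1. **Step 23 (semipinacol shift).**
   - Risks: ionisation of the tertiary dienylic silyl ether, participation of the C6-OTES oxygen, or interference from the acetal.
   - Fallback: drop the Lewis-acid/epoxide trigger and use a leaving-group-driven pinacol-type shift.
     - Build the East ketone from a glycerate unit carrying C9-OSiR3 and C9′-OTBS.
     - Add the dienyllithium from 27, then selectively unmask and mesylate C9-OH.
     - Promote the 1,2-alkenyl shift of the β-mesyloxy tertiary alcohol with Et3Al at −78 °C; this gives the same inversion at C9 without free cationic conditions.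
2. **Step 22 (dienyllithium addition to hindered ketone 12).**
   - Risks: enolisation, β-elimination of the silyloxy group, or Payne migration.
   - Fallback: change the bond-forming order. Add the dienyllithium to the small epoxy ketone 10, run the semipinacol shift there to obtain the C7–C24 ethyl ketone, protect C9′-OH, and form C6–C7 last by an Ipc-boron syn-aldol with aldehyde 7.
3. **Step 8 (aldol with an epoxy ketone and three interacting stereochemical elements).**
   - Risk: low diastereoselectivity, or damage to the oxirane by the boron triflate.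
   - Fallback: set C6 and C7 by an Evans syn-aldol of (S)-4-benzyl-3-propionyloxazolidin-2-one with 7 under auxiliary control. Then silylate C6-OH, convert the imide to the C8 aldehyde, add vinylmagnesium bromide, carry out a reagent-controlled Sharpless epoxidation of the allylic alcohol, and oxidise with Dess–Martin periodinane to reach 12.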